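**Plan**
- Retrosynthesis: cut the side-chain C=C (C5 aldehyde plus malonic acid), then the aryl ether bond O1–C7a of the dihydrofuran ring, then C2–C3 (aldol), then C3a–CH2 (enolate arylation of 5-iodovanillin).
- Enabling feature: O1 is bonded to aromatic carbon C7a of ring A, between C7 (OMe) and C3a, so the heterocycle can be closed at an sp2 carbon and the ionisable benzylic centre C2 is never disturbed.
- Forward: ring A is built from 5-iodovanillin as a triflate-bearing arylacetyl imide. A syn aldol with silyl-protected syringaldehyde (ring C) joins the chain at C2–C3. After reduction and primary silylation the only ring made in the route, the five-membered O-heterocycle (ring B), closes at O1–C7a, and the acrylic acid is added last.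
- Stereochemistry: C2 and C3 are both set in the Evans syn aldol directed by (S)-4-benzyl-2-oxazolidinone. The syn (2S,3S) adduct becomes the trans (2S,3R) ring because ring closure breaks no bond at either centre. The E-alkene comes from the decarboxylative condensation.

Key step: step 10

Remark: the SMILES is read as the trans (2S,3R) isomer; ring C is carried as a triisopropylsilyl ether because a benzyl ether could be removed only by hydrogenolysis (which would saturate the acrylic acid) or by boron halides (which would also attack the benzylic C2–O1 ether).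

**Route**

Step 1
Reactants: 1 5-iodovanillin (4-hydroxy-3-iodo-5-methoxybenzaldehyde)
Product: 2 4-formyl-2-iodo-6-methoxyphenyl trifluoromethanesulfonate
Conditions: Tf2O, pyridine, CH2Cl2, 0 °C
Reagents that add atoms: trifluoromethanesulfonic anhydride, O=S(=O)(OS(=O)(=O)C(F)(F)F)C(F)(F)F
Why: Phenol O-triflation turns the oxygen on the future C7a into a leaving group, while aldehyde, iodide and methyl ether are inert to Tf2O/pyridine.

Step 2
Reactants: 2 aryl triflate aldehyde
Product: 3 4-(1,3-dioxolan-2-yl)-2-iodo-6-methoxyphenyl trifluoromethanesulfonate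
Conditions: HOCH2CH2OH, p-TsOH·H2O (cat.), toluene, reflux, Dean–Stark
Reagents that add atoms: ethylene glycol, OCCO
Why: Acid-catalysed acetalisation with azeotropic removal of water masks the aldehyde against the organozinc, boron enolate and hydride reagents to come, and aryl iodide and triflate are stable to the acid.

Step 3
Reactants: 3 iodo triflate acetal
Product: 4 ethyl 2-[5-(1,3-dioxolan-2-yl)-3-methoxy-2-(trifluoromethylsulfonyloxy)phenyl]acetate
Conditions: BrZnCH2CO2Et (from BrCH2CO2Et and Zn dust, THF), Pd(dba)2 (3 mol%), P(t-Bu)3 (3 mol%), THF, rt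
Reagents that add atoms: (2-ethoxy-2-oxoethyl)zinc bromide, CCOC(=O)C[Zn]Br (made from ethyl bromoacetate, CCOC(=O)CBr, and zinc)
Why: Negishi-type arylation of a Reformatsky reagent should be selective because, with Pd/P(t-Bu)3, insertion into the carbon–iodine bond is far faster than into the aryl triflate, and the weakly basic zinc enolate leaves acetal and sulfonate alone.

Step 4
Reactants: 4 ethyl arylacetate
Product: 5 2-[5-(1,3-dioxolan-2-yl)-3-methoxy-2-(trifluoromethylsulfonyloxy)phenyl]acetic acid
Conditions: LiOH·H2O, THF/H2O (3:1), 0 °C; then cold 1 M HCl to pH 4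
Reagents that add atoms: lithium hydroxide, [Li+].[OH-] (supplies the new carboxyl oxygen)
Why: Ester saponification should be selective because hydroxide attacks the unhindered arylacetate carbonyl at 0 °C faster than the sulfonyl sulfur of the flanked triflate, the dioxolane is base-stable, and acidification stops at pH 4 to spare it.

Step 5
Reactants: 5 arylacetic acid; 6 (S)-4-benzyl-2-oxazolidinone
Product: 8 (S)-4-benzyl-3-{2-[5-(1,3-dioxolan-2-yl)-3-methoxy-2-(trifluoromethylsulfonyloxy)phenyl]acetyl}oxazolidin-2-one, via mixed pivalic anhydride 7 (not isolated)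
Conditions: t-BuCOCl, Et3N, THF, −20 °C; then 6, LiCl, −20 °C to rt
Reagents that add atoms: pivaloyl chloride, CC(C)(C)C(=O)Cl (its atoms stay only in intermediate 7)
Why: N-Acylation of the auxiliary through a mixed anhydride works because the LiCl/Et3N-activated oxazolidinone attacks the less hindered arylacetyl carbonyl of the pivalic mixed anhydride.

Step 6
Reactants: 9 syringaldehyde (4-hydroxy-3,5-dimethoxybenzaldehyde)
Product: 10 3,5-dimethoxy-4-(triisopropylsilyloxy)benzaldehyde
Conditions: i-Pr3SiCl, imidazole, DMF, rt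
Reagents that add atoms: chlorotriisopropylsilane, CC(C)[Si](Cl)(C(C)C)C(C)C
Why: Imidazole-promoted phenol silylation caps the ring-C phenol as a hindered ether that resists base and hydride and that fluoride can remove at the end without touching the alkene or the benzylic ether.

Step 7
Reactants: 8 arylacetyl imide; 10 silylated syringaldehyde
Product: 13 (S)-4-benzyl-3-[(2S,3S)-2-{5-(1,3-dioxolan-2-yl)-3-methoxy-2-[(trifluoromethylsulfonyl)oxy]phenyl}-3-hydroxy-3-{3,5-dimethoxy-4-[(triisopropylsilyl)oxy]phenyl}propanoyl]oxazolidin-2-one, via Z-dibutylboron enolate 11 (not isolated), via dibutylboron aldolate 12 (not isolated)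
Conditions: n-Bu2BOTf, i-Pr2NEt, CH2Cl2, −78 to 0 °C; then 10, −78 to 0 °C; pH 7 phosphate buffer, MeOH, 30% H2O2, 0 °C
Reagents that add atoms: dibutylboron trifluoromethanesulfonate, CCCCB(CCCC)OS(=O)(=O)C(F)(F)F (its atoms stay only in intermediates 11 and 12)
Why: In this Evans syn aldol the Z-boron enolate adds to the aldehyde through a closed chair (Zimmerman–Traxler) transition state on the face opposite the auxiliary benzyl group, which sets the (2S,3S) syn pair that becomes C3 and C2 of the target.

Step 8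
Reactants: 13 syn aldol adduct
Product: 14 (1S,2R)-2-{5-(1,3-dioxolan-2-yl)-3-methoxy-2-[(trifluoromethylsulfonyl)oxy]phenyl}-1-{3,5-dimethoxy-4-[(triisopropylsilyl)oxy]phenyl}propane-1,3-diol
Conditions: LiBH4, H2O (1 equiv), Et2O/THF, 0 °C
Reagents that add atoms: none
Why: Reductive cleavage of the N-acyl oxazolidinone by LiBH4 reduces the activated exocyclic carbonyl to the primary alcohol and releases the auxiliary, while aryl triflate, acetal and silyl ether are inert and the cold, short reaction limits retro-aldol (the descriptor at the former α-carbon changes from S to R by priority only).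

Step 9
Reactants: 14 diol
Product: 15 (1S,2R)-3-[(tert-butyldimethylsilyl)oxy]-2-{5-(1,3-dioxolan-2-yl)-3-methoxy-2-[(trifluoromethylsulfonyl)oxy]phenyl}-1-{3,5-dimethoxy-4-[(triisopropylsilyl)oxy]phenyl}propan-1-ol
Conditions: TBSCl, imidazole, CH2Cl2, 0 °C
Reagents that add atoms: tert-butyldimethylsilyl chloride, CC(C)(C)[Si](C)(C)Cl
Why: Selective silylation works because the unhindered primary hydroxyl reacts much faster than the crowded secondary benzylic one, and the cap is needed because a free primary hydroxyl could equally close a five-membered ring onto C7a.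

Step 10
Reactants: 15 syn hydroxy triflate
Product: 16 (2S,3R)-3-{[(tert-butyldimethylsilyl)oxy]methyl}-2-{3,5-dimethoxy-4-[(triisopropylsilyl)oxy]phenyl}-5-(1,3-dioxolan-2-yl)-7-methoxy-2,3-dihydrobenzofuran
Conditions: Pd2(dba)3 (2.5 mol%), 2-(di-tert-butylphosphino)-3-methoxy-6-methyl-2',4',6'-triisopropylbiphenyl (RockPhos, 6 mol%), Cs2CO3, toluene, 80 °C
Reagents that add atoms: none
Why: Zerovalent palladium bound to the bulky biaryl di-tert-butylphosphine inserts into the C7a–O(triflate) bond to give an arylpalladium triflate (divalent palladium); the neighbouring secondary hydroxyl displaces triflate, Cs2CO3 removes its proton, and C–O reductive elimination from the six-membered oxapalladacycle forms O1–C7a and returns zerovalent palladium. The closest known reaction type is the intramolecular Buchwald–Hartwig etherification of aryl halides and sulfonates with tethered secondary alcohols. Ring B closes as a five-membered ring by a formal 5-exo attack of oxygen on the aromatic carbon, realised as reductive elimination rather than as a substitution at C2. No stereocentre is made: only the O–H and the C7a–O(triflate) bonds are broken, so the (1S,2R) syn precursor is carried unchanged into the trans (2S,3R) ring. The step needs reductive elimination to outrun β-hydride loss from the benzylic alkoxide and carbonate attack at the sulfonyl sulfur, which the hindered electron-rich ligand, the weak poorly soluble base and the favourable ring size should secure. Site selectivity is secured by the silyl cap on the primary hydroxyl, the only other oxygen that could close a five-membered ring onto C7a.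

Step 11
Reactants: 16 protected dihydrobenzofuran
Product: 17 (2S,3R)-2-{3,5-dimethoxy-4-[(triisopropylsilyl)oxy]phenyl}-3-(hydroxymethyl)-7-methoxy-2,3-dihydrobenzofuran-5-carbaldehyde
Conditions: 1 M aq. HCl, THF, rt
Reagents that add atoms: water, O
Why: Acid hydrolysis of the acetal and the alkyl silyl ether unmasks the C5 aldehyde and the primary alcohol, while the aryl triisopropylsilyl ether and, at room temperature, the benzylic C2–O1 ether are stable to dilute HCl.

Step 12
Reactants: 17 aldehyde; 18 malonic acid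
Product: 20 (E)-3-[(2S,3R)-2-{3,5-dimethoxy-4-[(triisopropylsilyl)oxy]phenyl}-3-(hydroxymethyl)-7-methoxy-2,3-dihydrobenzofuran-5-yl]acrylic acid, via arylidenemalonic acid 19 (not isolated)
Conditions: pyridine, piperidine (cat.), 80 °C
Reagents that add atoms: none
Why: Knoevenagel–Doebner condensation, amine-catalysed addition of malonic acid followed by decarboxylation in pyridine, should give the thermodynamically favoured E-acrylic acid directly, with no ester to hydrolyse.

Step 13
Reactants: 20 silyl-protected acid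
Product: 21 (E)-3-[(2S,3R)-2-(4-hydroxy-3,5-dimethoxyphenyl)-3-(hydroxymethyl)-7-methoxy-2,3-dihydrobenzofuran-5-yl]acrylic acid
Conditions: Bu4NF, THF, 0 °C; then dilute HCl to pH 3
Reagents that add atoms: none
Why: Fluoride desilylation expels the phenoxide from silicon within minutes at 0 °C, conditions that leave the acrylic acid, the primary alcohol and both stereocentres untouched, and any silyl ether already lost in step 12 arrives at the same product.

**Compound list**

1 | 5-iodovanillin (4-hydroxy-3-iodo-5-methoxybenzaldehyde) | COc1cc(C=O)cc(I)c1O | starting material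
2 | 4-formyl-2-iodo-6-methoxyphenyl trifluoromethanesulfonate | COc1cc(C=O)cc(I)c1OS(=O)(=O)C(F)(F)F | intermediate
3 | 4-(1,3-dioxolan-2-yl)-2-iodo-6-methoxyphenyl trifluoromethanesulfonate | COc1cc(C2OCCO2)cc(I)c1OS(=O)(=O)C(F)(F)F | intermediate
4 | ethyl 2-[5-(1,3-dioxolan-2-yl)-3-methoxy-2-(trifluoromethylsulfonyloxy)phenyl]acetate | CCOC(=O)Cc1cc(C2OCCO2)cc(OC)c1OS(=O)(=O)C(F)(F)F | intermediate
5 | 2-[5-(1,3-dioxolan-2-yl)-3-methoxy-2-(trifluoromethylsulfonyloxy)phenyl]acetic acid | OC(=O)Cc1cc(C2OCCO2)cc(OC)c1OS(=O)(=O)C(F)(F)F | intermediate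
6 | (S)-4-benzyl-2-oxazolidinone | O=C1N[C@@H](Cc2ccccc2)CO1 | starting material
7 | mixed anhydride of acid 5 with pivalic acid (not isolated) | CC(C)(C)C(=O)OC(=O)Cc1cc(C2OCCO2)cc(OC)c1OS(=O)(=O)C(F)(F)F | intermediate
8 | (S)-4-benzyl-3-{2-[5-(1,3-dioxolan-2-yl)-3-methoxy-2-(trifluoromethylsulfonyloxy)phenyl]acetyl}oxazolidin-2-one | O=C(Cc1cc(C2OCCO2)cc(OC)c1OS(=O)(=O)C(F)(F)F)N1[C@@H](Cc2ccccc2)COC1=O | intermediate
9 | syringaldehyde (4-hydroxy-3,5-dimethoxybenzaldehyde) | COc1cc(C=O)cc(OC)c1O | starting material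
10 | 3,5-dimethoxy-4-(triisopropylsilyloxy)benzaldehyde | COc1cc(C=O)cc(OC)c1O[Si](C(C)C)(C(C)C)C(C)C | intermediate
11 | Z-dibutylboron enolate of imide 8, aryl cis to O–B (not isolated) | CCCCB(CCCC)O/C(=C\c1cc(C2OCCO2)cc(OC)c1OS(=O)(=O)C(F)(F)F)N1[C@@H](Cc2ccccc2)COC1=O | intermediate
12 | O-dibutylboryl aldolate of 13 (not isolated) | COc1cc([C@@H](OB(CCCC)CCCC)[C@@H](C(=O)N2[C@@H](Cc3ccccc3)COC2=O)c2cc(C3OCCO3)cc(OC)c2OS(=O)(=O)C(F)(F)F)cc(OC)c1O[Si](C(C)C)(C(C)C)C(C)C | intermediate
13 | (S)-4-benzyl-3-[(2S,3S)-2-{5-(1,3-dioxolan-2-yl)-3-methoxy-2-[(trifluoromethylsulfonyl)oxy]phenyl}-3-hydroxy-3-{3,5-dimethoxy-4-[(triisopropylsilyl)oxy]phenyl}propanoyl]oxazolidin-2-one (syn aldol adduct) | COc1cc([C@@H](O)[C@@H](C(=O)N2[C@@H](Cc3ccccc3)COC2=O)c2cc(C3OCCO3)cc(OC)c2OS(=O)(=O)C(F)(F)F)cc(OC)c1O[Si](C(C)C)(C(C)C)C(C)C | intermediate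
14 | (1S,2R)-2-{5-(1,3-dioxolan-2-yl)-3-methoxy-2-[(trifluoromethylsulfonyl)oxy]phenyl}-1-{3,5-dimethoxy-4-[(triisopropylsilyl)oxy]phenyl}propane-1,3-diol | COc1cc([C@@H](O)[C@@H](CO)c2cc(C3OCCO3)cc(OC)c2OS(=O)(=O)C(F)(F)F)cc(OC)c1O[Si](C(C)C)(C(C)C)C(C)C | intermediate
15 | (1S,2R)-3-[(tert-butyldimethylsilyl)oxy]-2-{5-(1,3-dioxolan-2-yl)-3-methoxy-2-[(trifluoromethylsulfonyl)oxy]phenyl}-1-{3,5-dimethoxy-4-[(triisopropylsilyl)oxy]phenyl}propan-1-ol | COc1cc([C@@H](O)[C@@H](CO[Si](C)(C)C(C)(C)C)c2cc(C3OCCO3)cc(OC)c2OS(=O)(=O)C(F)(F)F)cc(OC)c1O[Si](C(C)C)(C(C)C)C(C)C | intermediate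
16 | (2S,3R)-3-{[(tert-butyldimethylsilyl)oxy]methyl}-2-{3,5-dimethoxy-4-[(triisopropylsilyl)oxy]phenyl}-5-(1,3-dioxolan-2-yl)-7-methoxy-2,3-dihydrobenzofuran (trans) | COc1cc([C@H]2Oc3c(OC)cc(C4OCCO4)cc3[C@@H]2CO[Si](C)(C)C(C)(C)C)cc(OC)c1O[Si](C(C)C)(C(C)C)C(C)C | intermediate
17 | (2S,3R)-2-{3,5-dimethoxy-4-[(triisopropylsilyl)oxy]phenyl}-3-(hydroxymethyl)-7-methoxy-2,3-dihydrobenzofuran-5-carbaldehyde | COc1cc([C@H]2Oc3c(OC)cc(C=O)cc3[C@@H]2CO)cc(OC)c1O[Si](C(C)C)(C(C)C)C(C)C | intermediate
18 | malonic acid | OC(=O)CC(=O)O | starting material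
19 | 2-{[(2S,3R)-2-{3,5-dimethoxy-4-[(triisopropylsilyl)oxy]phenyl}-3-(hydroxymethyl)-7-methoxy-2,3-dihydrobenzofuran-5-yl]methylidene}malonic acid (not isolated) | COc1cc([C@H]2Oc3c(OC)cc(C=C(C(=O)O)C(=O)O)cc3[C@@H]2CO)cc(OC)c1O[Si](C(C)C)(C(C)C)C(C)C | intermediate
20 | (E)-3-[(2S,3R)-2-{3,5-dimethoxy-4-[(triisopropylsilyl)oxy]phenyl}-3-(hydroxymethyl)-7-methoxy-2,3-dihydrobenzofuran-5-yl]acrylic acid | COc1cc([C@H]2Oc3c(OC)cc(/C=C/C(=O)O)cc3[C@@H]2CO)cc(OC)c1O[Si](C(C)C)(C(C)C)C(C)C | intermediate
21 | (E)-3-[(2S,3R)-2-(4-hydroxy-3,5-dimethoxyphenyl)-3-(hydroxymethyl)-7-methoxy-2,3-dihydrobenzofuran-5-yl]acrylic acid | COc1cc([C@H]2Oc3c(OC)cc(/C=C/C(=O)O)cc3[C@@H]2CO)cc(OC)c1O | target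

**Step count and risks**

Total steps: 13. Longest linear sequence: 12 (steps 1–5 and 7–13); step 6 is a one-step side branch.

Steps most likely to fail:

1. Step 10. Insertion of palladium into the doubly ortho-substituted C7a sulfonate may be slow, so that β-hydride loss from the benzylic alkoxide (ketone plus reduced arene) or base cleavage of the S–O bond overtakes ring closure. The fallback closes the same ring from the other side, at O1–C2, by known acid chemistry. It sets out from 15. Aqueous Et4NOH in dioxane at rt is expected to hydrolyse the aryl triflate and, under the same conditions, the aryl silyl ether, giving the bisphenol F1. Treatment with 1 M HCl in THF (rt to 40 °C) should ionise the p-hydroxybenzylic alcohol, let the ring-A phenol close onto C2 under thermodynamic control to the trans ring (C3, set by the aldol, is untouched), and hydrolyse acetal and silyl ether in the same pot to give the phenolic aldehyde F2. Knoevenagel–Doebner condensation of F2 with malonic acid 18 (pyridine, cat. piperidine), through the arylidenemalonic acid F3, then gives the target, so this fallback rejoins the route at 21.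

2. Step 3. The hindered arylpalladium iodide next to the triflate may not take up the zinc enolate, so that loss of iodine by reduction or insertion at the sulfonate competes; the hydroxide of step 4 is a second threat to the sulfonate. The fallback brings in the two-carbon acid as an allyl group and sets out from 3. Stille coupling with allyltributylstannane (PdCl2(PPh3)2, dioxane, 90 °C, no chloride additive, conditions under which iodide reacts and triflate does not) should give the allylarene F4. Lemieux–Johnson cleavage (OsO4 cat., NaIO4, 2,6-lutidine, dioxane/H2O) gives the arylacetaldehyde F5, and Pinnick oxidation (NaClO2, NaH2PO4, 2-methyl-2-butene, t-BuOH/H2O) gives the acid. The fallback rejoins the route at 5 and makes step 4 unnecessary.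

3. Step 8. The metal aldolate formed on hydride treatment of the α-aryl adduct may fragment by retro-aldol or epimerise at the acidic α-carbon before the imide is reduced. The fallback blocks this pathway by masking the secondary hydroxyl first and sets out from 13. TESOTf/2,6-lutidine (CH2Cl2, −78 °C) gives the triethylsilyl ether F6, and LiBH4 (Et2O/THF, 0 °C) reduces the imide without a free aldolate to give the primary alcohol F7. TBSCl/imidazole gives the bis-silyl ether F8, and PPTS in EtOH at 0 °C removes the more labile secondary triethylsilyl group. The fallback rejoins the route at 15 and replaces step 9.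

**Further compounds**

F1 | step 10 | (1S,2R)-3-[(tert-butyldimethylsilyl)oxy]-2-[5-(1,3-dioxolan-2-yl)-2-hydroxy-3-methoxyphenyl]-1-(4-hydroxy-3,5-dimethoxyphenyl)propan-1-ol | COc1cc([C@@H](O)[C@@H](CO[Si](C)(C)C(C)(C)C)c2cc(C3OCCO3)cc(OC)c2O)cc(OC)c1O
F2 | step 10 | (2S,3R)-2-(4-hydroxy-3,5-dimethoxyphenyl)-3-(hydroxymethyl)-7-methoxy-2,3-dihydrobenzofuran-5-carbaldehyde | COc1cc([C@H]2Oc3c(OC)cc(C=O)cc3[C@@H]2CO)cc(OC)c1O
F3 | step 10 | 2-{[(2S,3R)-2-(4-hydroxy-3,5-dimethoxyphenyl)-3-(hydroxymethyl)-7-methoxy-2,3-dihydrobenzofuran-5-yl]methylidene}malonic acid | COc1cc([C@H]2Oc3c(OC)cc(C=C(C(=O)O)C(=O)O)cc3[C@@H]2CO)cc(OC)c1O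
F4 | step 3 | 2-allyl-4-(1,3-dioxolan-2-yl)-6-methoxyphenyl trifluoromethanesulfonate | C=CCc1cc(C2OCCO2)cc(OC)c1OS(=O)(=O)C(F)(F)F
F5 | step 3 | 4-(1,3-dioxolan-2-yl)-2-methoxy-6-(2-oxoethyl)phenyl trifluoromethanesulfonate | O=CCc1cc(C2OCCO2)cc(OC)c1OS(=O)(=O)C(F)(F)F
F6 | step 8 | (S)-4-benzyl-3-[(2S,3S)-2-{5-(1,3-dioxolan-2-yl)-3-methoxy-2-[(trifluoromethylsulfonyl)oxy]phenyl}-3-[(triethylsilyl)oxy]-3-{3,5-dimethoxy-4-[(triisopropylsilyl)oxy]phenyl}propanoyl]oxazolidin-2-one | COc1cc([C@@H](O[Si](CC)(CC)CC)[C@@H](C(=O)N2[C@@H](Cc3ccccc3)COC2=O)c2cc(C3OCCO3)cc(OC)c2OS(=O)(=O)C(F)(F)F)cc(OC)c1O[Si](C(C)C)(C(C)C)C(C)C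
F7 | step 8 | (2R,3S)-2-{5-(1,3-dioxolan-2-yl)-3-methoxy-2-[(trifluoromethylsulfonyl)oxy]phenyl}-3-[(triethylsilyl)oxy]-3-{3,5-dimethoxy-4-[(triisopropylsilyl)oxy]phenyl}propan-1-ol | COc1cc([C@@H](O[Si](CC)(CC)CC)[C@@H](CO)c2cc(C3OCCO3)cc(OC)c2OS(=O)(=O)C(F)(F)F)cc(OC)c1O[Si](C(C)C)(C(C)C)C(C)C
F8 | step 8 | O-triethylsilyl ether of 15 at the secondary (1S) hydroxyl, (1S,2R) configuration | COc1cc([C@@H](O[Si](CC)(CC)CC)[C@@H](CO[Si](C)(C)C(C)(C)C)c2cc(C3OCCO3)cc(OC)c2OS(=O)(=O)C(F)(F)F)cc(OC)c1O[Si](C(C)C)(C(C)C)C(C)C
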